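Assumption: aldehydes 2 and 4 are bought as catalogue vanillin derivatives. Lignan numbering is used for atom labels (C7/C8/C9 = carbinol half, C7'/C8'/C9' = ring-aryl half). The route has not been run; conditions are proposals.

**Retrosynthetic overview**
- The tetrahydrofuran is the last ring formed, by C9–O to C7' closure (5-exo oxa-1,6-addition to a p-quinone methide) of an acyclic tetraol. The single free phenol selects which benzylic carbinol may ionise.
- The tetraol comes from LiAlH4 reduction of a trans-α,β-disubstituted γ-butyrolactone. The C8'–C7' bond is made by a lactone-enolate aldol with an ester-protected vanillin.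
- The β-(hydroxybenzyl)-γ-butyrolactone comes from an L-proline cross-aldol of methyl 4-oxobutanoate with TBS-vanillin, then reduction and lactonisation. This sets C7 and C8.
- Ring order: γ-lactone first (temporary, relays C8 to C8'), opened by reduction, then the tetrahydrofuran.

**Route**

Step 1
Reactants: 1 methyl 4-oxobutanoate; 2 4-[(tert-butyldimethylsilyl)oxy]-3-methoxybenzaldehyde
Product: 3 (4R)-4-[(R)-(4-TBSO-3-methoxyphenyl)(hydroxy)methyl]oxolan-2-one
Conditions: L-proline (20 mol %), DMF, 4 °C, slow addition of 1 (2 equiv); then MeOH, NaBH4, 0 °C, one pot; lactonises on work-up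
Reagents that add atoms: none
Why: The L-proline enamine of 1 adds to aldehyde 2 through the H-bonded Houk–List transition state (direct asymmetric cross-aldol) to give the anti aldol, setting C7 (R) and C8 (R); immediate NaBH4 reduction prevents epimerisation and the primary alcohol closes onto the methyl ester.

Step 2
Reactants: 3; 4 4-formyl-2-methoxyphenyl 2-methylpropanoate (vanillin isobutyrate)
Product: 5 (3S,4R)-3-[(RS)-hydroxy(4-isobutyryloxy-3-methoxyphenyl)methyl]-4-[(R)-(4-TBSO-3-methoxyphenyl)(hydroxy)methyl]oxolan-2-one (C7' epimer mixture)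
Conditions: LiHMDS (2.2 equiv), THF, −78 °C; then 4 (1.2 equiv), −78 °C, 30 min; AcOH quench at −78 °C
Reagents that add atoms: none
Why: The lithium enolate of the lactone (formed as the alkoxide–enolate dianion) adds to 4 anti to the C4 substituent (lactone-enolate aldol), setting C8' trans to C8; the C7' carbinol forms as a mixture, which is harmless because step 4 is stereoconvergent.

Step 3
Reactants: 5
Product: 6 (1R,2R,3R,4RS)-1-(4-TBSO-3-methoxyphenyl)-4-(4-hydroxy-3-methoxyphenyl)-2,3-bis(hydroxymethyl)butane-1,4-diol
Conditions: LiAlH4 (5 equiv), THF, −10 → 0 °C; Rochelle salt work-up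
Reagents that add atoms: none
Why: LiAlH4 reduces the lactone to the 1,4-diol and cleaves the aryl ester (LiAlH4 reduction), freeing only the ring-B phenol, while the aryl silyl ether and all stereocentres are untouched at ≤0 °C.

Step 4
Reactants: 6
Product: 7 4-[(2S,3R,4R)-4-[(R)-(4-TBSO-3-methoxyphenyl)(hydroxy)methyl]-3-(hydroxymethyl)oxolan-2-yl]-2-methoxyphenol
Conditions: (PhO)2P(O)OH (10 mol %), 4 Å MS, MeCN, 0 °C → rt
Reagents that add atoms: none
Why: Proposed new method: a phenol-gated, phosphoric-acid-catalysed dehydrative cycloetherification — the acid H-bonds to the free ring-B phenol and the C7'–OH, water leaves to give a transient enolisable alkyl p-quinone methide (both C7' epimers converge on it), and the primary C9–OH adds 5-exo (oxa-1,6-addition) so the aryl ends up trans to both ring neighbours, setting C7' (S) (also the thermodynamic isomer, as the closure is reversible); the C7 carbinol is para to OTBS, cannot form a quinone methide, and is expected to be neither ionised nor competitive as a secondary nucleophile, so C7 (R) survives unprotected; closest known reaction type: Brønsted-acid generation of aryl-stabilised p-quinone methides from p-hydroxybenzyl alcohols with 1,6-addition of O-nucleophiles, and classical acid cyclodehydration of 1,4-diols to 2-aryl-tetrahydrofuran lignans, neither shown for selecting between two benzylic carbinols and two hydroxyl types in an unprotected tetraol.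

Step 5
Reactants: 7
Product: 8 4-[(2S,3R,4R)-4-[(R)-hydroxy(4-hydroxy-3-methoxyphenyl)methyl]-3-(hydroxymethyl)oxolan-2-yl]-2-methoxyphenol
Conditions: TBAF (2.2 equiv), AcOH (2.2 equiv), THF, 0 °C; pH 7 buffer work-up
Reagents that add atoms: none
Why: Buffered fluoride cleaves the aryl silyl ether (silyl ether deprotection) without acid, so the p-hydroxybenzylic C7–OH is not ionised and neither furofuran closure nor C7 epimerisation occurs.

**Compound list**
1 | methyl 4-oxobutanoate | COC(=O)CCC=O | starting material
2 | 4-[(tert-butyldimethylsilyl)oxy]-3-methoxybenzaldehyde | COc1cc(C=O)ccc1O[Si](C)(C)C(C)(C)C | starting material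
3 | (4R)-4-[(R)-(4-TBSO-3-methoxyphenyl)(hydroxy)methyl]oxolan-2-one | O=C1OC[C@H]([C@@H](O)c2ccc(O[Si](C)(C)C(C)(C)C)c(OC)c2)C1 | intermediate
4 | 4-formyl-2-methoxyphenyl 2-methylpropanoate | COc1cc(C=O)ccc1OC(=O)C(C)C | starting material
5 | (3S,4R)-3-[(RS)-hydroxy(4-isobutyryloxy-3-methoxyphenyl)methyl]-4-[(R)-(4-TBSO-3-methoxyphenyl)(hydroxy)methyl]oxolan-2-one | O=C1OC[C@H]([C@@H](O)c2ccc(O[Si](C)(C)C(C)(C)C)c(OC)c2)[C@H]1C(O)c3ccc(OC(=O)C(C)C)c(OC)c3 | intermediate
6 | (1R,2R,3R,4RS)-1-(4-TBSO-3-methoxyphenyl)-4-(4-hydroxy-3-methoxyphenyl)-2,3-bis(hydroxymethyl)butane-1,4-diol | OC[C@H]([C@@H](O)c1ccc(O[Si](C)(C)C(C)(C)C)c(OC)c1)[C@H](CO)C(O)c1ccc(O)c(OC)c1 | intermediate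
7 | 4-[(2S,3R,4R)-4-[(R)-(4-TBSO-3-methoxyphenyl)(hydroxy)methyl]-3-(hydroxymethyl)oxolan-2-yl]-2-methoxyphenol | COc1cc([C@H]2OC[C@H]([C@@H](O)c3ccc(O[Si](C)(C)C(C)(C)C)c(OC)c3)[C@@H]2CO)ccc1O | intermediate
8 | 4-[(2S,3R,4R)-4-[(R)-hydroxy(4-hydroxy-3-methoxyphenyl)methyl]-3-(hydroxymethyl)oxolan-2-yl]-2-methoxyphenol | COc1cc([C@H]2OC[C@H]([C@@H](O)c3ccc(O)c(OC)c3)[C@@H]2CO)ccc1O | target

**Totals**
Total steps: 5. Longest linear sequence: 5.

**Steps most likely to fail**
1. Step 4 (proposed new step). Risks are closure by the secondary C7–OH (giving a 2,5-diaryl tetrahydrofuran), Friedel–Crafts attack by ring A, and tautomerisation of the quinone methide to a vinylphenol. Fallback (known chemistry): silylate the C7–OH of 3 (TBSOTf, 2,6-lutidine) before the aldol. The triol from LiAlH4 then has one free benzylic OH and no competing secondary hydroxyl, and the ring is closed by conventional CSA-mediated cyclodehydration. The final TBAF step removes both silyl groups (+1 step).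
2. Step 2. Risks are retro-aldol, translactonisation, or acyl transfer between lithium alkoxides and the aryl ester. Fallback: change to a silyl-enolate approach. Make the TBS ether of 3, convert it to the silyl ketene acetal (TBSOTf, Et3N), and run a BF3·OEt2 Mukaiyama aldol with 4. This gives the same trans selectivity with no lithium alkoxides.
3. Step 1. The electron-rich aldehyde 2 is a slow acceptor, so self-aldol of 1 may compete. Fallback: run the proline aldol on the more electrophilic ester-protected aldehyde 4, then exchange the phenol protecting group (K2CO3/MeOH, then phenol-selective TBSCl/imidazole) to reach 3 (+2 operations).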